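The runs were generated by integration with made-up constants, noise included.

1. I started from a balance: I took each substrate molecule turned over to cost one reagent molecule. That cost was my assumption, and the readings did not measure it; in the dawn flask, left-handed substrate plus left-handed product came to 50.3 % at 120 min, against 50.0 % charged.

| flask | left-handed substrate | right-handed substrate | reagent | catalyst | remark | time |
|---|---|---|---|---|---|---|
| dawn | 0.10 M | 0.10 M | 0.11 M (fed, over 2.0 h) | 1.1 mM | the very flask that is asked about, followed so far |  |
| autumn | 0.10 M | 0.10 M | 0.055 M (fed, over 2.0 h) | 1.1 mM | run made earlier |  |
| flask | 0.10 M | 0.10 M | 0.110 M (fed, over 2.0 h) | 1.1 mM |  | 4.0 h |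

- dawn (time / min: left-handed substrate / %, left-handed product / %): 10.0: 50.3, 1.0; 15.0: 49.4, 1.0; 20.0: 49.5, 0.9; 30.0: 48.6, 2.1; 50.0: 45.4, 3.8; 80.0: 41.0, 9.0; 120: 33.8, 16.5
- autumn (time / h: left-handed substrate / %, left-handed product / %): 0.167: 49.5, 0.4; 0.417: 49.2, 0.1; 0.833: 47.7, 1.6; 1.33: 45.7, 4.8; 1.50: 43.0, 5.8; 2.00: 40.7, 8.4; 3.00: 35.8, 13.9

(scatter of a reading: 0.5 percentage points)

- catalyst is single-handed; left-handed substrate and right-handed substrate are mirror images of each other, charged as a racemate, each of them at the stated concentration

* share of the left-handed substrate and right-handed substrate together used up at 4.0 h
* left-handed product at 4.0 h, in percent of the left-handed substrate and right-handed substrate together charged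
* amount of left-handed product if the flask were left three thousand times as long, in percent of the left-handed substrate and right-handed substrate together charged

2. So I counted c(reagent) against c(left-handed substrate) + c(right-handed substrate). The reagent budget, the share of both substrates together that the whole reagent charge can turn over, came to 55.0 %. Reagent is therefore the limiting reagent.

3. I then turned the question round. For left-handed substrate to vanish from this flask, the budget had to cover its 50.0 %, which leaves the right-handed substrate at most 5 percentage points. Right-handed substrate was never read, so my own reckoning gave a bound and no point value: conv stays at or below the budget.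

4. The forecast gave 38 %, 29 % and 39 %. It assigned a second reagent drain to the right-handed substrate and wrote that “it is poorly defined and could be reagent decay”. Against the budget, its 39 % gives the right-handed substrate 16 points, more than the margin.

5. The flask gave 38.3 %, 29.7 % and 40.4 %.

    reagent + catalyst + left-handed substrate → catalyst + left-handed product (k = 1.31 L² mol⁻² s⁻¹)
    reagent + catalyst + right-handed substrate → catalyst + right-handed product (k = 0.275 L² mol⁻² s⁻¹)

At 4.00 h the flask kept 30 % of its reagent, and the budget times the used part gives 38.5 %, beside the conv of 38.3 %. At 40.0 h, with reagent down to 0.0312 %, conv stood at 55.0 %, the budget again. Right-handed product then held 14.6 %, more than the margin, and left-handed substrate 9.63 % remained. The neighbouring flask with 0.27 M of reagent has a budget of 135 %. It kept 50 % of its reagent at 4.00 h, which reckons to 67.5 % against its conv of 67.7 %, and its left-handed substrate stood at 3.55 %.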